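**Retrosynthetic overview**

1. Target 19 ← protonation and hydrogenolysis of two benzyl ethers ← disodium bis-sulfate 17 ← sulfation of 7-OH and 4'-OH (5-OH is hydrogen-bonded to C4=O and inert) ← 3,3'-di-O-benzylquercetin 16 ← removal of three allyl ethers ← flavone 15.
2. Key disconnection of 15 at O1–C8a: this aryl ether bond of ring C sits on ring A next to C4a, which carries the C4 carbonyl, so the enol oxygen of a 2-bromoaryl 1,3-diketone (14) can replace bromide at C8a under copper catalysis.
3. 14 ← oxidation ← aldol 13 ← C3–C4 bond formation between ring-A aldehyde 4 and the enolate of α-benzyloxy ketone 11 (ring B plus C2 and C3).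
4. 4 ← 5-bromoresorcinol 1 (bis-allylation, Vilsmeier formylation); 11 ← 2-(benzyloxy)phenol 5 (para-bromination, allylation, Br–Li exchange) and Weinreb amide 9 from benzyloxyacetyl chloride 8.
5. Ring order: rings A and B are bought; ring C is the only ring formed (step 9).

Key step: step 9

Assumption: the target is taken as the free bis(hydrogen sulfate) as drawn; because aryl hydrogen sulfates hydrolyse readily in acid, the sulfate esters are carried as sodium salts and protonated only in the last operation.
Remark: 13 (mixture of diastereomers) and 14 are racemic and are written without configuration; their stereocentres are not controlled, are lost by step 9, and the target has none.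

**Route**

Step 1
Reactants: 1 5-bromoresorcinol
Product: 2 1,3-bis(allyloxy)-5-bromobenzene
Conditions: allyl bromide (2.4 equiv), K2CO3, DMF, 50 °C
Reagents that add atoms: allyl bromide, C=CCBr
Why: Williamson etherification (SN2) of both phenoxides should proceed cleanly, the aryl bromide being inert to carbonate.

Step 2
Reactants: 2 1,3-bis(allyloxy)-5-bromobenzene
Product: 4 2,4-bis(allyloxy)-6-bromobenzaldehyde, via iminium dichlorophosphate 3 (not isolated)
Conditions: POCl3, DMF, 0 to 70 °C; then aq NaOAc, rt
Reagents that add atoms: N,N-dimethylformamide, CN(C)C=O; water, O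
Why: Vilsmeier–Haack formylation of 1-bromo-3,5-dialkoxybenzenes is known to go to the carbon ortho to bromine (para to one alkoxy group, ortho to the other) rather than to the more crowded carbon between the two alkoxy groups, and hydrolysis of iminium salt 3 then frees the aldehyde.

Step 3
Reactants: 5 2-(benzyloxy)phenol
Product: 6 2-(benzyloxy)-4-bromophenol
Conditions: NBS, MeCN, 0 °C
Reagents that add atoms: N-bromosuccinimide, O=C1CCC(=O)N1Br
Why: Electrophilic aromatic bromination should go para to the free hydroxyl, the stronger director, as it does for guaiacol.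

Step 4
Reactants: 6 2-(benzyloxy)-4-bromophenol
Product: 7 1-(allyloxy)-2-(benzyloxy)-4-bromobenzene
Conditions: allyl bromide, K2CO3, acetone, reflux
Reagents that add atoms: allyl bromide, C=CCBr
Why: Williamson etherification of the single phenol fixes the allyl group on the oxygen para to bromine, which becomes O4'.

Step 5
Reactants: 8 benzyloxyacetyl chloride
Product: 9 2-(benzyloxy)-N-methoxy-N-methylacetamide
Conditions: MeNH(OMe)·HCl, Et3N, CH2Cl2, 0 °C to rt
Reagents that add atoms: N,O-dimethylhydroxylamine hydrochloride, CNOC.Cl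
Why: N-acylation of the hydroxylamine by the acid chloride is a standard Weinreb amide preparation.

Step 6
Reactants: 7 1-(allyloxy)-2-(benzyloxy)-4-bromobenzene; 9 2-(benzyloxy)-N-methoxy-N-methylacetamide
Product: 11 1-[4-(allyloxy)-3-(benzyloxy)phenyl]-2-(benzyloxy)ethan-1-one, via aryllithium 10 (not isolated)
Conditions: n-BuLi, THF, −78 °C; then 9, −78 to 0 °C; 1 M HCl, 0 °C
Reagents that add atoms: none
Why: Bromine–lithium exchange at −78 °C leaves the allyl and benzyl ethers alone, and the Weinreb ketone synthesis stops at the ketone because the chelated tetrahedral adduct survives until the acid quench.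

Step 7
Reactants: 11 1-[4-(allyloxy)-3-(benzyloxy)phenyl]-2-(benzyloxy)ethan-1-one; 4 2,4-bis(allyloxy)-6-bromobenzaldehyde
Product: 13 1-[4-(allyloxy)-3-(benzyloxy)phenyl]-2-(benzyloxy)-3-[2,4-bis(allyloxy)-6-bromophenyl]-3-hydroxypropan-1-one (racemic mixture of diastereomers), via lithium enolate 12 (not isolated)
Conditions: LiN(SiMe3)2, THF, −78 °C; then 4, −78 °C; AcOH quench at −78 °C
Reagents that add atoms: none
Why: Aldol addition of the chelated lithium enolate to the non-enolisable aldehyde forms the future C3–C4 bond, and the two new stereocentres are left uncontrolled because steps 8 and 9 remove both.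

Step 8
Reactants: 13 aldol adduct
Product: 14 (±)-1-[4-(allyloxy)-3-(benzyloxy)phenyl]-2-(benzyloxy)-3-[2,4-bis(allyloxy)-6-bromophenyl]propane-1,3-dione
Conditions: Dess–Martin periodinane, CH2Cl2, 0 °C to rt
Reagents that add atoms: none
Why: Dess–Martin oxidation converts β-hydroxy ketones into 1,3-diketones under neutral conditions that spare allyl ethers, benzyl ethers and the aryl bromide; both diastereomers of 13 should give the same racemic diketone.

Step 9
Reactants: 14 (±)-2-bromoaryl α-benzyloxy 1,3-diketone
Product: 15 5,7-bis(allyloxy)-2-[4-(allyloxy)-3-(benzyloxy)phenyl]-3-(benzyloxy)-4H-chromen-4-one (5,7,4'-tri-O-allyl-3,3'-di-O-benzylquercetin)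
Conditions: CuI (10 mol %), 1,10-phenanthroline (20 mol %), K2CO3 (2 equiv), 4 Å molecular sieves, DMF, 100 °C, Ar
Reagents that add atoms: none
Why: K2CO3 removes the acidic C2–H of the propanedione chain of 14 and the potassium diketonate passes its enolate to phenanthroline-bound monovalent copper; the copper then inserts into the C8a–Br bond, which the ortho acyl group activates and holds close, and C–O reductive elimination from the resulting trivalent aryl copper enolate forms O1–C8a and returns monovalent copper. The closest known reaction type is the copper-catalysed intramolecular Ullmann O-arylation of 1-(2-haloaryl)-1,3-diketones, an established flavone synthesis, applied here to a diketone that carries a 2-benzyloxy group. Ring C, the only ring formed, closes in a six-membered (6-exo) mode by attack of the enolate oxygen of the distal carbonyl (the one on the side of ring B) on the aryl carbon, after rotation about the C3–C4 bond has turned ring A toward that oxygen. No stereocentre is created, and the racemic C2–H centre of 14 becomes the sp2 carbon C3 of the chromone. The step needs O- over C-arylation and the distal over the proximal oxygen, and geometry secures both, since C-arylation or attack by the proximal oxygen would demand a four-membered ring. Anhydrous carbonate and molecular sieves should hold back retro-Claisen cleavage, and at 100 °C the allyl ethers stay well below the temperature of Claisen rearrangement.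

Step 10
Reactants: 15 5,7,4'-tri-O-allyl-3,3'-di-O-benzylquercetin
Product: 16 3-(benzyloxy)-2-[3-(benzyloxy)-4-hydroxyphenyl]-5,7-dihydroxy-4H-chromen-4-one (3,3'-di-O-benzylquercetin)
Conditions: Pd(PPh3)4 (5 mol %), morpholine, THF, rt
Reagents that add atoms: none
Why: Tsuji–Trost deallylation, in which zerovalent palladium ionises each aryl allyl ether to a π-allyl complex and a phenoxide and morpholine traps the allyl group, should free the three phenols and leave the benzyl ethers untouched.

Step 11
Reactants: 16 3,3'-di-O-benzylquercetin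
Product: 17 disodium 3-(benzyloxy)-2-[3-(benzyloxy)-4-(sulfonatooxy)phenyl]-5-hydroxy-4-oxo-4H-chromen-7-yl sulfate
Conditions: SO3·pyridine (6 equiv), pyridine, 40 °C; then aq NaHCO3; C18 chromatography
Reagents that add atoms: sulfur trioxide–pyridine complex, O=S(=O)([O-])[n+]1ccccc1; sodium hydrogencarbonate, [Na+].OC([O-])=O
Why: O-sulfation with an SO3–amine complex should take the 7-OH and 4'-OH only, because the 5-OH is tied to the C4 carbonyl by a hydrogen bond and O3 and O3' are blocked as benzyl ethers.

Step 12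
Reactants: 17 disodium dibenzyl bis-sulfate
Product: 19 3',5-dihydroxy-4',7-bis(sulfooxy)flavonol (quercetin 7,4'-bis(hydrogen sulfate)), via disodium salt 18 (not isolated)
Conditions: H2 (1 atm), 10% Pd/C, MeOH–H2O, rt; filter; then HCl (2.0 equiv), H2O, 0 °C; C18 desalting, freeze-drying
Reagents that add atoms: none
Why: Catalytic hydrogenolysis cleaves the two benzyl ethers while aryl sulfate salts and the C2=C3 bond of the flavonol are stable at neutral pH, and cold protonation of salt 18 with exactly two equivalents of acid gives the free acid.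

**Compound list**

1 | 5-bromoresorcinol | Oc1cc(O)cc(Br)c1 | starting material
2 | 1,3-bis(allyloxy)-5-bromobenzene | C=CCOc1cc(Br)cc(OCC=C)c1 | intermediate
3 | N-[2,4-bis(allyloxy)-6-bromobenzylidene]-N-methylmethanaminium dichlorophosphate | C[N+](C)=Cc1c(Br)cc(OCC=C)cc1OCC=C.[O-]P(=O)(Cl)Cl | intermediate (not isolated)
4 | 2,4-bis(allyloxy)-6-bromobenzaldehyde | O=Cc1c(Br)cc(OCC=C)cc1OCC=C | intermediate
5 | 2-(benzyloxy)phenol | Oc1ccccc1OCc1ccccc1 | starting material
6 | 2-(benzyloxy)-4-bromophenol | Oc1ccc(Br)cc1OCc1ccccc1 | intermediate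
7 | 1-(allyloxy)-2-(benzyloxy)-4-bromobenzene | C=CCOc1ccc(Br)cc1OCc1ccccc1 | intermediate
8 | benzyloxyacetyl chloride | O=C(Cl)COCc1ccccc1 | starting material
9 | 2-(benzyloxy)-N-methoxy-N-methylacetamide | CON(C)C(=O)COCc1ccccc1 | intermediate
10 | [4-(allyloxy)-3-(benzyloxy)phenyl]lithium | [Li]c1ccc(OCC=C)c(OCc2ccccc2)c1 | intermediate (not isolated)
11 | 1-[4-(allyloxy)-3-(benzyloxy)phenyl]-2-(benzyloxy)ethan-1-one | O=C(COCc1ccccc1)c1ccc(OCC=C)c(OCc2ccccc2)c1 | intermediate
12 | lithium (Z)-enolate of 11 | [Li]O/C(=C\OCc1ccccc1)c1ccc(OCC=C)c(OCc2ccccc2)c1 | intermediate (not isolated)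
13 | 1-[4-(allyloxy)-3-(benzyloxy)phenyl]-2-(benzyloxy)-3-[2,4-bis(allyloxy)-6-bromophenyl]-3-hydroxypropan-1-one (racemic, mixture of diastereomers) | OC(c1c(Br)cc(OCC=C)cc1OCC=C)C(OCc1ccccc1)C(=O)c1ccc(OCC=C)c(OCc2ccccc2)c1 | intermediate
14 | (±)-1-[4-(allyloxy)-3-(benzyloxy)phenyl]-2-(benzyloxy)-3-[2,4-bis(allyloxy)-6-bromophenyl]propane-1,3-dione | O=C(c1c(Br)cc(OCC=C)cc1OCC=C)C(OCc1ccccc1)C(=O)c1ccc(OCC=C)c(OCc2ccccc2)c1 | intermediate (key-step precursor)
15 | 5,7,4'-tri-O-allyl-3,3'-di-O-benzylquercetin | O=c1c(OCc2ccccc2)c(-c2ccc(OCC=C)c(OCc3ccccc3)c2)oc2cc(OCC=C)cc(OCC=C)c12 | intermediate (key-step product)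
16 | 3,3'-di-O-benzylquercetin | O=c1c(OCc2ccccc2)c(-c2ccc(O)c(OCc3ccccc3)c2)oc2cc(O)cc(O)c12 | intermediate
17 | disodium 3,3'-di-O-benzylquercetin 7,4'-bis(sulfate) | O=c1c(OCc2ccccc2)c(-c2ccc(OS(=O)(=O)[O-])c(OCc3ccccc3)c2)oc2cc(OS(=O)(=O)[O-])cc(O)c12.[Na+].[Na+] | intermediate
18 | disodium quercetin 7,4'-bis(sulfate) | O=c1c(O)c(-c2ccc(OS(=O)(=O)[O-])c(O)c2)oc2cc(OS(=O)(=O)[O-])cc(O)c12.[Na+].[Na+] | intermediate (not isolated)
19 | 3',5-dihydroxy-4',7-bis(sulfooxy)flavonol | O=c1c(O)c(-c2ccc(OS(=O)(=O)O)c(O)c2)oc2cc(OS(=O)(=O)O)cc(O)c12 | target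

**Step count**

Total: 12 steps. Longest linear sequence: 9 steps (3, 4, 6, 7, 8, 9, 10, 11, 12, from 2-(benzyloxy)phenol).

**Steps most likely to fail, with fallbacks**

Step 9 (key step). The diketonate may fragment by retro-Claisen cleavage under hot basic conditions, copper may insert only slowly into the electron-rich, hindered C–Br bond, or the bromide may be reduced off. The fallback closes ring C at O1–C2 by cyclodehydration of a 2-hydroxyaryl diketone (Baker–Venkataraman route); it sets out from 7 and comes back at 15. Hoesch acylation of phloroglucinol with benzyloxyacetonitrile (ZnCl2, HCl, Et2O, 0 °C) would give 2-(benzyloxy)-1-(2,4,6-trihydroxyphenyl)ethan-1-iminium chloride F1, which hot water hydrolyses to 2-(benzyloxy)-1-(2,4,6-trihydroxyphenyl)ethan-1-one F2. Allyl bromide (2 equiv) and K2CO3 in acetone should then give 1-[2,4-bis(allyloxy)-6-hydroxyphenyl]-2-(benzyloxy)ethan-1-one F3, the chelated ortho hydroxyl staying free. Aryllithium 10, made from 7 as in step 6, is quenched with CO2 to give 4-(allyloxy)-3-(benzyloxy)benzoic acid F4. Esterification of F3 with F4 (EDC·HCl, DMAP, CH2Cl2) gives 3,5-bis(allyloxy)-2-[(benzyloxy)acetyl]phenyl 4-(allyloxy)-3-(benzyloxy)benzoate F5. LiN(SiMe3)2 in THF brings about the Baker–Venkataraman acyl shift to 1-[2,4-bis(allyloxy)-6-hydroxyphenyl]-2-(benzyloxy)-3-[4-(allyloxy)-3-(benzyloxy)phenyl]propane-1,3-dione F6, and TsOH in toluene at 80 °C closes the pyranone to 15.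

Step 7. Addition to the hindered, electron-rich aldehyde may stay incomplete or revert (retro-aldol) on work-up, and the adduct may lose water. The fallback makes the diketone by C-acylation instead of aldol addition and oxidation; it sets out from 4 and 11 and comes back at 14, so step 8 is not needed. Pinnick oxidation of 4 (NaClO2, NaH2PO4, 2-methyl-2-butene, t-BuOH–H2O) gives 2,4-bis(allyloxy)-6-bromobenzoic acid F7, and oxalyl chloride with catalytic DMF in CH2Cl2 gives 2,4-bis(allyloxy)-6-bromobenzoyl chloride F8. Soft enolisation of 11 with MgBr2·OEt2 and i-Pr2NEt in CH2Cl2, followed by C-acylation of the magnesium enolate with F8, should give 14 directly.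

Step 11. Sulfation may stop at a monosulfate or, if forced, reach the 5-OH, and the dianionic salt may be lost on purification. The fallback carries the sulfates as neutral, protected diesters; it sets out from 16 and comes back at 17. 2,2,2-Trichloroethyl chlorosulfate (2.2 equiv) with Et3N and DMAP in THF gives 3,3'-di-O-benzylquercetin 7,4'-bis(2,2,2-trichloroethyl sulfate) F9, which can be purified on silica. Zn dust and HCO2NH4 in MeOH remove the trichloroethyl groups by reductive β-elimination to give diammonium 3,3'-di-O-benzylquercetin 7,4'-bis(sulfate) F10. Aqueous NaOH (2 equiv) and evaporation then give 17.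

**Further compounds**

F1 | step 9 | 2-(benzyloxy)-1-(2,4,6-trihydroxyphenyl)ethan-1-iminium chloride | [NH2+]=C(COCc1ccccc1)c1c(O)cc(O)cc1O.[Cl-]
F2 | step 9 | 2-(benzyloxy)-1-(2,4,6-trihydroxyphenyl)ethan-1-one | O=C(COCc1ccccc1)c1c(O)cc(O)cc1O
F3 | step 9 | 1-[2,4-bis(allyloxy)-6-hydroxyphenyl]-2-(benzyloxy)ethan-1-one | O=C(COCc1ccccc1)c1c(O)cc(OCC=C)cc1OCC=C
F4 | step 9 | 4-(allyloxy)-3-(benzyloxy)benzoic acid | OC(=O)c1ccc(OCC=C)c(OCc2ccccc2)c1
F5 | step 9 | 3,5-bis(allyloxy)-2-[(benzyloxy)acetyl]phenyl 4-(allyloxy)-3-(benzyloxy)benzoate | O=C(COCc1ccccc1)c1c(OC(=O)c2ccc(OCC=C)c(OCc3ccccc3)c2)cc(OCC=C)cc1OCC=C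
F6 | step 9 | 1-[2,4-bis(allyloxy)-6-hydroxyphenyl]-2-(benzyloxy)-3-[4-(allyloxy)-3-(benzyloxy)phenyl]propane-1,3-dione | O=C(c1c(O)cc(OCC=C)cc1OCC=C)C(OCc1ccccc1)C(=O)c1ccc(OCC=C)c(OCc2ccccc2)c1
F7 | step 7 | 2,4-bis(allyloxy)-6-bromobenzoic acid | OC(=O)c1c(Br)cc(OCC=C)cc1OCC=C
F8 | step 7 | 2,4-bis(allyloxy)-6-bromobenzoyl chloride | O=C(Cl)c1c(Br)cc(OCC=C)cc1OCC=C
F9 | step 11 | 3,3'-di-O-benzylquercetin 7,4'-bis(2,2,2-trichloroethyl sulfate) | O=c1c(OCc2ccccc2)c(-c2ccc(OS(=O)(=O)OCC(Cl)(Cl)Cl)c(OCc3ccccc3)c2)oc2cc(OS(=O)(=O)OCC(Cl)(Cl)Cl)cc(O)c12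
F10 | step 11 | diammonium 3,3'-di-O-benzylquercetin 7,4'-bis(sulfate) | O=c1c(OCc2ccccc2)c(-c2ccc(OS(=O)(=O)[O-])c(OCc3ccccc3)c2)oc2cc(OS(=O)(=O)[O-])cc(O)c12.[NH4+].[NH4+]
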